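A closed, stirred vessel at constant temperature holds substrate and a smaller charge of capture agent. Substrate turns into target and isomer of the product A, and capture agent can take a part of the material away as trapped intermediate.

| flask | substrate | capture agent | remark | time |
|---|---|---|---|---|
| amber | 0.080 M | 0.024 M | run made earlier |  |
| east | 0.080 M | 0.0160 M |  | 3.0 h |
| west | 0.25 M | 0.0160 M |  | 3.0 h |
| north-east | 0.80 M | 0.0160 M |  | 3.0 h |

amber run (percent of the substrate charged)

| time / min | target / % | isomer of the product A / % | trapped intermediate / % |
|---|---|---|---|
| 3.00 | 1.0 | 0.3 | 0 |
| 4.00 | 1.8 | 0.3 | 0 |
| 6.00 | 3.3 | 1.0 | 0.1 |
| 10.0 | 6.9 | 3.1 | 0 |
| 15.0 | 10.7 | 5.1 | 0.3 |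
| 25.0 | 16.6 | 10.0 | 0 |
| 40.0 | 20.7 | 16.5 | 0 |

(standard deviation of a reading: 0.3 percentage points)

- no earlier run changes the charge of capture agent; that part of a forecast is a guess
- "hardly changes" means that all values lie within two and a half points (for a concentration: within two and a half percent of the largest)

1. share of target in all that became target or isomer of the product A or trapped intermediate or isomer of the product B for east, west, north-east, in this order
2. the course of these numbers from the first flask to the last (falls all the way / falls, then rises / rises, then falls / hardly changes / rises all the way)

The new flasks keep capture agent at 0.0160 M and raise substrate from 0.080 M to 0.80 M, so I write the balance of capture agent. Capture agent is the smaller charge in each new flask, so by the charges it is the limiting reagent of the trapping step. If one capture agent holds one substrate's worth of material, trapped intermediate, in percent of the substrate charged, equals the charge ratio times the fraction of capture agent used. Full use gives what I call the capture ceiling, capture agent charged over substrate charged: 20.0 % in east, 6.40 % in west and 2.00 % in north-east.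

Does the flask come near that ceiling? The pace of trapping is a rate constant times capture agent times what it catches. The amber run, with 0.024 M of capture agent, shows no trapped reading above 0.3 %, which is one scatter, in 40.0 min. For a rough size, not a bound, I let that pace run for 3.0 h and scale it down to the new capture charge, which gives 0.900 % of the substrate charged. I assume first order in substrate, so this percentage stays the same when the charge rises, but no earlier run tests that or the scaling with capture agent. My figure lies below the tightest ceiling. Even taken wholly from target, it moves the share by about its own size, within the two and a half points of the margin, so my own reckoning says the row hardly changes. I set no level of my own.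

The forecast gives 20 %, 20 % and 20 %, so hardly changes, and states that “the reaction order is assumed first-order”. My shape agrees with it, and I reach it through the capture balance.

The three flasks give 26.6 %, 26.6 % and 26.6 %: the course hardly changes, at a level above the forecast.

    substrate → open intermediate (k = 0.0335 min⁻¹)
    open intermediate ⇌ target (K = 1.90, k = 0.0911 min⁻¹)
    open intermediate ⇌ isomer of the product A (K = 2.70, k = 0.0278 min⁻¹)
    open intermediate + capture agent → trapped intermediate (k = 0.0230 L mol⁻¹ min⁻¹)
    target ⇌ isomer of the product B (K = 1.40, k = 0.0622 min⁻¹)

In east at 3.00 h, target stands at 23.3 % of the substrate charged, with open intermediate at 12.1 % beside it. At that time north-east has used 38.0 % of its capture agent, which on its ceiling of 2.00 % comes to 0.760 %, and its trapped intermediate stands at 0.760 %. East, under a ceiling of 20.0 %, has used 4.67 % of its capture agent, which comes to 0.933 %, and its trapped intermediate stands at 0.933 %.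

(Readings and results stem from a simulated flask with constants of no real substance; noise was put on by code.)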